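## Analysis of the target

The target is a flavonol: a 4H-chromen-4-one (rings A and C) with a hydroxyl on C3 and a 4-hydroxy-3-methoxyphenyl ring B on C2. Ring A carries an oxygen on every carbon except C6: a free hydroxyl at C5, a 3-methylbut-2-enyl (prenyl) ether at C7, a methyl ether at C8 and the ring oxygen O1 at C8a. There is no stereocentre and no stereogenic double bond, since the prenyl alkene ends in two methyl groups. The prenyl aryl ether rules out hydrogenolysis, strong Brønsted or Lewis acids, electrophilic oxidants and long heating (ionisation, Claisen rearrangement). The free flavonol is also oxidised by air in basic solution. The difficulty lies in telling four oxygens apart on a 1,2,3,5-tetraoxygenated benzene and in choosing protecting groups that come off without hydrogenolysis. The strategy rests on C3 and C4 of ring C: they are adjacent and both oxygenated, so the enol–ketone there is the oxidised form of an acyloin between the formyl group on C4a of ring A and a formyl group on the carbon (C2) that bears ring B and O1.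

## Retrosynthetic reasoning

**Unmasking.** Target 22 is reached from 21 by freeing the 5-hydroxyl, and 21 from 20 by freeing the ring B phenol. The 5-oxygen is carried as a MOM acetal, which lies peri to the C4 carbonyl and is the most acid-labile group present, so it goes last under dilute acid. The ring B phenol is carried as a silyl ether removed by fluoride. No benzyl ether appears anywhere, because of the prenyl ether.

**C3–C4 (key disconnection).** In 20 this is the only C–C bond of ring C whose two ends are both oxygenated. Cutting it, with a formal reduction, gives dialdehyde 17, in which rings A and B are joined only through the C2–O1 ether. The forward reaction must turn one aldehyde into an acyl anion equivalent, close the six-membered ring to ketol 18 or 19, and oxidise the ketol. Neither regiochemistry nor configuration matters, because both ketols lead to the same diketone tautomer of 20.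

**Oxidation levels.** Dialdehyde 17 comes from diol 16, and 16 from aldehyde–ester 15. Hydride cannot distinguish the ring A aldehyde from the ester in 15, so both are reduced and both re-oxidised. This costs one step but avoids a protecting group on the aldehyde.

**C2–O1.** Cutting the ether of 15 gives ring A salicylaldehyde 9 and α-bromo ester 14. The carbon attacked is secondary but activated by aryl and ester and has no β-hydrogen, so SN2 by a hindered phenoxide is realistic. The cut is convergent and leaves two aromatic pieces of similar size.

**Ring B piece.** Bromide 14 comes from silyl ether 12 by bromination at the enolate carbon through ketene acetal 13. Ester 12 comes from 11, and 11 from homovanillic acid 10.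

**Prenyl ether.** Aldehyde 9 comes from dihydroxy aldehyde 7 and prenyl bromide 8. The hydroxyl para to the formyl group is more acidic and not chelated, so it can be alkylated in the presence of the ortho hydroxyl. That ortho hydroxyl is the future O1.

**Protecting-group switch on ring A.** Compound 7 comes from 6 by desilylation, and 6 from 5 by acetal formation on the only free phenol. This places the MOM group on O5 without any selectivity question.

**Formyl carbon.** Aldehyde 5 comes from phenol 4 by ortho-formylation. Both ortho carbons of 4 are equivalent and the para carbon is blocked, so only one product is possible.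

**O5.** Phenol 4 comes from arene 2 through boronate 3. The carbon para to the methoxy group is meta to both silyloxy groups and out of reach of electrophiles, but it is the only C–H without an ortho neighbour, which is what sterically controlled C–H borylation selects. Arene 2 is the bis-silyl ether of commercial 1.

## Alternatives that were turned down

**Alternative 1:** Ring C would be disconnected at C4a–C4 and C4–C3. In the forward sense aryl iodide A2, the enolate of α-alkoxy ketone A3 and one carbonyl carbon are joined under palladium-catalysed carbonylative α-arylation to give 2-alkoxy-1,3-diketone A1.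
- For it: this is the most convergent plan. It forms two C–C bonds in one step and delivers C3 and C4 at the final oxidation level, so acid alone would close ring C. On convergence and on avoiding redox adjustments it is stronger than the chosen route.
- Against it: A2 is a very electron-rich aryl iodide with two ortho substituents, so oxidative addition and reaction at the crowded acylpalladium centre are slow. Direct α-arylation without carbonyl insertion and O-acylation of the enolate compete, and A1 can undergo retro-Claisen cleavage.
- For this target the benzyl ethers of A1 are the larger problem. They can only go by hydrogenolysis before the prenyl group is present, so the prenyl ether would have to be placed last on tetraphenol A4, where the 7-hydroxyl competes with the 4'- and 3-hydroxyls.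
- In its place the chosen route carries the prenyl ether from a simple benzaldehyde, where the choice between two hydroxyls is dependable. It uses a metal-free ring closure and protecting groups that leave the prenyl ether alone.

**Alternative 2:** Ring A would be built last, by disconnection of C5–C6, C7–C8 and C4a–C5. Acid chloride A6 is dehydrochlorinated by an amine to ketene A7, which adds siloxyalkyne A8 in a [2+2] sense. The cyclobutenone opens (4π) to a dienylketene, which closes (6π) onto the pyranone double bond and tautomerises to A5.
- For it: the mechanism places all ring A substituents without any selective protection. The 5-hydroxyl emerges free and the 7-oxygen is uniquely marked as a silyl ether, ready for prenylation. On differentiation of the ring A oxygens it is stronger than the chosen route, which relies on one selective alkylation.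
- Against it: A6 is an advanced 2,6-disubstituted 3-acyloxy-4-pyranone that already contains ring B, and making it is about as demanding as a flavonol synthesis. A7 is an alkoxyketene on an electron-poor heterocycle and can dimerise. The electrocyclisation must use a double bond that is part of a vinylogous ester and needs heat. A8 is sensitive.
- The chosen route forms fewer bonds in its key step, but starts from two cheap aromatic compounds and is shorter overall.

**Alternative 3:** Ring C would be disconnected at C4–C4a. The (E)-3-aryloxyacrylic acid A10 is activated as a mixed anhydride and acylates the free ortho carbon of its ring A ether to give A9.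
- For it: only one ortho carbon is free and it is strongly activated, so regiochemistry is not in question. C3 and C4 arrive at the right oxidation level and ring A needs no formyl group. The pivalates on O3 and O4' would make a late 7-O-prenylation after hydrogenolysis selective, since only the chelated 5-hydroxyl competes. On that point it equals the chosen route and is better than Alternative 1.
- Against it: A10 is a tetrasubstituted alkene bearing four different heteroatom or aryl groups, and the carboxyl must be cis to the aryloxy group. A stereocontrolled synthesis is hard, and the wrong isomer cannot cyclise unless the acid isomerises it. The acidic acylating medium also endangers benzyl ethers on a highly activated ring.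
- The chosen route moves the uncertainty from making a stereodefined precursor to the ring closure itself. Its precursor comes from ordinary alkylation and redox steps.

Key step: step 13

Remarks on the chemistry:
- 2-Methoxyresorcinol is taken as the commercial entry to ring A.
- The ring B phenol is carried as a triisopropylsilyl ether, which withstands carbonate and hydride better than a tert-butyldimethylsilyl ether.
- The diol is oxidised with a periodinane and not with activated DMSO, because the trioxygenated benzylic alkoxysulfonium ion would ionise.

## Route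

**Step 1**
Reactants: 1 2-methoxyresorcinol (2-methoxybenzene-1,3-diol)
Product: 2 1,3-bis(tert-butyldimethylsilyloxy)-2-methoxybenzene
Conditions: TBSCl (2.3 equiv), imidazole, DMF, rt
Reagents that add atoms: tert-butyldimethylsilyl chloride, CC(C)(C)[Si](C)(C)Cl
Why: Routine silylation of phenols; the bulky silyl ethers shield C4 and C6 in the next step and later come off with fluoride without touching an acetal.

**Step 2**
Reactants: 2 1,3-bis(tert-butyldimethylsilyloxy)-2-methoxybenzene
Product: 4 3,5-bis(tert-butyldimethylsilyloxy)-4-methoxyphenol, via aryl pinacol boronate 3 (not isolated)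
Conditions: B2pin2 (1.0 equiv), [Ir(OMe)(cod)]2 (1.5 mol %), 4,4'-di-tert-butyl-2,2'-bipyridine (3 mol %), THF, 80 °C; then KHSO5 (Oxone), acetone–H2O, 0 °C
Reagents that add atoms: potassium peroxymonosulfate, [K+].OOS(=O)(=O)[O-] (the phenol oxygen of 4); bis(pinacolato)diboron, CC1(C)OB(OC1(C)C)B1OC(C)(C)C(C)(C)O1 (the boryl group of 3)
Why: Iridium-catalysed C–H borylation is governed by sterics and should take place only at C5, the one C–H without an ortho substituent; oxidation of the C–B bond (aryl shift from boron to oxygen) then gives the phenol whose oxygen becomes O5.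

**Step 3**
Reactants: 4 3,5-bis(tert-butyldimethylsilyloxy)-4-methoxyphenol
Product: 5 2,4-bis(tert-butyldimethylsilyloxy)-6-hydroxy-3-methoxybenzaldehyde
Conditions: MgCl2, Et3N, (CH2O)n, MeCN, reflux
Reagents that add atoms: paraformaldehyde (formaldehyde), C=O
Why: Magnesium-mediated ortho-formylation of a phenol (Casnati–Skattebøl reaction): the magnesium phenoxide delivers formaldehyde to the ortho carbon and the bound benzylic alkoxide passes hydride to a second formaldehyde; both ortho carbons are equivalent and the para carbon is blocked, so one aldehyde should form.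

**Step 4**
Reactants: 5 2,4-bis(tert-butyldimethylsilyloxy)-6-hydroxy-3-methoxybenzaldehyde
Product: 6 2,4-bis(tert-butyldimethylsilyloxy)-3-methoxy-6-(methoxymethoxy)benzaldehyde
Conditions: MOMCl, i-Pr2NEt, CH2Cl2, 0 to 40 °C
Reagents that add atoms: chloromethyl methyl ether, COCCl
Why: O-Alkylation of the only free phenol with a reactive α-chloro ether and a hindered amine; this fixes the acetal on the future O5 without any selectivity problem.

**Step 5**
Reactants: 6 2,4-bis(tert-butyldimethylsilyloxy)-3-methoxy-6-(methoxymethoxy)benzaldehyde
Product: 7 2,4-dihydroxy-3-methoxy-6-(methoxymethoxy)benzaldehyde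
Conditions: Bu4NF (2.2 equiv), AcOH, THF, 0 °C
Reagents that add atoms: none
Why: Fluoride cleaves aryl silyl ethers through the strong Si–F bond while the acetal and the aldehyde are inert; acetic acid buffers the phenoxides.

**Step 6**
Reactants: 7 2,4-dihydroxy-3-methoxy-6-(methoxymethoxy)benzaldehyde; 8 prenyl bromide (1-bromo-3-methylbut-2-ene)
Product: 9 2-hydroxy-3-methoxy-6-(methoxymethoxy)-4-(3-methylbut-2-enyloxy)benzaldehyde
Conditions: 8 (1.05 equiv), KHCO3, DMF, rt
Reagents that add atoms: none
Why: Williamson ether synthesis under a weak base: the 4-hydroxyl is para to the formyl group, more acidic and not hydrogen-bonded, whereas the 2-hydroxyl is chelated to the carbonyl and flanked on both sides, so one equivalent of the allylic bromide should alkylate O4 only.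

**Step 7**
Reactants: 10 homovanillic acid
Product: 11 methyl 2-(4-hydroxy-3-methoxyphenyl)acetate
Conditions: MeOH, H2SO4 (cat.), reflux
Reagents that add atoms: methanol, CO
Why: Fischer esterification driven by methanol as solvent.

**Step 8**
Reactants: 11 methyl 2-(4-hydroxy-3-methoxyphenyl)acetate
Product: 12 methyl 2-[3-methoxy-4-(triisopropylsilyloxy)phenyl]acetate
Conditions: TIPSCl, imidazole, DMF, rt
Reagents that add atoms: triisopropylsilyl chloride, CC(C)[Si](Cl)(C(C)C)C(C)C
Why: Silylation of the phenol; the triisopropylsilyl ether should survive amide base, carbonate, hydride and the carbene step and leaves with fluoride at the end.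

**Step 9**
Reactants: 12 methyl 2-[3-methoxy-4-(triisopropylsilyloxy)phenyl]acetate
Product: 14 methyl 2-bromo-2-[3-methoxy-4-(triisopropylsilyloxy)phenyl]acetate (racemic), via silyl ketene acetal 13 (not isolated)
Conditions: LiN(SiMe3)2, THF, −78 °C; TMSCl; then NBS, −78 to 0 °C
Reagents that add atoms: N-bromosuccinimide, O=C1CCC(=O)N1Br (the bromine of 14); chlorotrimethylsilane, C[Si](C)(C)Cl (the silyl group of 13)
Why: α-Bromination of an ester through its enolate, trapped as ketene acetal 13, which takes up electrophilic bromine at carbon; the detour avoids coupling of enolate with product and bromination of the electron-rich ring, and the new stereocentre is racemic and is lost in step 13.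

**Step 10**
Reactants: 9 2-hydroxy-3-methoxy-6-(methoxymethoxy)-4-(3-methylbut-2-enyloxy)benzaldehyde; 14 methyl 2-bromo-2-[3-methoxy-4-(triisopropylsilyloxy)phenyl]acetate
Product: 15 methyl 2-[2-formyl-6-methoxy-3-(methoxymethoxy)-5-(3-methylbut-2-enyloxy)phenoxy]-2-[3-methoxy-4-(triisopropylsilyloxy)phenyl]acetate (racemic)
Conditions: K2CO3, MeCN, rt
Reagents that add atoms: none
Why: Williamson ether synthesis (SN2): the phenoxide of 9 displaces bromide from a carbon activated by aryl and ester that has no β-hydrogen, so elimination cannot compete; room temperature and a heterogeneous carbonate should keep the product from enolising toward the neighbouring aldehyde.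

**Step 11**
Reactants: 15 the aldehyde–ester
Product: 16 2-[2-(hydroxymethyl)-6-methoxy-3-(methoxymethoxy)-5-(3-methylbut-2-enyloxy)phenoxy]-2-[3-methoxy-4-(triisopropylsilyloxy)phenyl]ethanol (racemic)
Conditions: i-Bu2AlH (5 equiv), CH2Cl2, −78 to 0 °C; aq. potassium sodium tartrate
Reagents that add atoms: none
Why: Hydride reduction of aldehyde and ester to primary alcohols; silyl ether, acetal and allyl ether are inert, and the neutral tartrate work-up spares the acid-sensitive trioxygenated benzylic alcohol.

**Step 12**
Reactants: 16 the diol
Product: 17 2-[2-formyl-6-methoxy-3-(methoxymethoxy)-5-(3-methylbut-2-enyloxy)phenoxy]-2-[3-methoxy-4-(triisopropylsilyloxy)phenyl]acetaldehyde (racemic)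
Conditions: Dess–Martin periodinane (3 equiv), NaHCO3, CH2Cl2, 0 °C to rt; used crude
Reagents that add atoms: none
Why: Oxidation of both primary alcohols by a hypervalent iodine reagent under buffered conditions; it is free of chloride and amine base, so the benzylic position cannot be ionised to a chloride and the enolisable α-aryl-α-aryloxy aldehyde is not exposed to base.

**Step 13**
Reactants: 17 the dialdehyde
Product: 20 3-hydroxy-8-methoxy-5-(methoxymethoxy)-2-[3-methoxy-4-(triisopropylsilyloxy)phenyl]-7-(3-methylbut-2-enyloxy)-4H-chromen-4-one, via 4-hydroxychroman-3-one ketol 18 (not isolated), via 3-hydroxychroman-4-one ketol 19 (not isolated)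
Conditions: 2-(pentafluorophenyl)-6,7-dihydro-5H-pyrrolo[2,1-c][1,2,4]triazol-2-ium tetrafluoroborate (20 mol %), i-Pr2NEt (20 mol %), CH2Cl2 (0.02 M), rt; then activated MnO2 (excess), rt
Reagents that add atoms: none
Why: The amine sets free the triazolylidene, which adds to an aldehyde of 17; proton transfer gives the Breslow intermediate, an acyl anion equivalent, which attacks the second aldehyde and then releases the carbene from the ketol. The closest known reaction type is the carbene-catalysed intramolecular crossed benzoin of salicylaldehyde-tethered carbonyl compounds to chromanone ketols, together with the crossed acyloin condensation between an aliphatic and an ortho-substituted aromatic aldehyde. Ring C closes in the 6-exo-trig mode with formation of C3–C4. The less hindered aliphatic aldehyde should be the donor, since the doubly ortho-substituted ring A aldehyde forms a Breslow intermediate reluctantly but accepts well, which gives 18; if the roles are exchanged 19 forms, and 18 and 19 also interconvert through their common enediol. The two new stereocentres and the one at C2 are uncontrolled and do not matter, because MnO2 dehydrogenates every ketol isomer to the same chroman-3,4-dione, whose enol tautomer is the pyranone 20. The step needs no regio- or stereoselectivity, but it needs chemoselectivity: ring closure must beat intermolecular acyloin formation, which dilution and the six-membered transition state secure, and C–C bond formation must beat both expulsion of the ring A phenoxide from the Breslow intermediate of the α-aryloxy aldehyde (internal redox to an aryl ester) and base-induced aldol closure of the enolisable aldehyde. Against these the substrate offers an electron-rich phenoxide that is only a moderate leaving group and an acceptor aldehyde held next to the nucleophilic carbon, and the conditions offer an N-pentafluorophenyl triazolium catalyst of the kind that favours acyl anion over redox chemistry, a weak amine in catalytic amount and a solvent of low polarity. MnO2 is added only after 17 is consumed, so that it cannot oxidise a Breslow intermediate to an acyl azolium ion.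

**Step 14**
Reactants: 20 the silyl-protected flavonol
Product: 21 3-hydroxy-2-(4-hydroxy-3-methoxyphenyl)-8-methoxy-5-(methoxymethoxy)-7-(3-methylbut-2-enyloxy)-4H-chromen-4-one
Conditions: Bu4NF, AcOH, THF, 0 °C, under argon
Reagents that add atoms: none
Why: Fluoride-induced cleavage of the aryl silyl ether; the acetic acid buffer keeps the flavonol from standing as a phenoxide in air.

**Step 15**
Reactants: 21 the 5-O-MOM flavonol
Product: 22 3,5-dihydroxy-2-(4-hydroxy-3-methoxyphenyl)-8-methoxy-7-(3-methylbut-2-enyloxy)-4H-chromen-4-one (the target)
Conditions: 1 M aq. HCl, MeOH–THF, rt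
Reagents that add atoms: none
Why: Acid-catalysed cleavage of the acetal: the MOM group on O5 lies peri to the C4 carbonyl, where hydrogen bonding to the carbonyl oxygen assists loss of the oxocarbenium ion, so dilute acid at room temperature should suffice and leave the prenyl and methyl ethers alone.

## Compound list

1 | 2-methoxyresorcinol (2-methoxybenzene-1,3-diol) | COc1c(O)cccc1O | starting material
2 | 1,3-bis(tert-butyldimethylsilyloxy)-2-methoxybenzene | COc1c(O[Si](C)(C)C(C)(C)C)cccc1O[Si](C)(C)C(C)(C)C | intermediate
3 | 2-[3,5-bis(tert-butyldimethylsilyloxy)-4-methoxyphenyl]-4,4,5,5-tetramethyl-1,3,2-dioxaborolane (not isolated) | COc1c(O[Si](C)(C)C(C)(C)C)cc(B2OC(C)(C)C(C)(C)O2)cc1O[Si](C)(C)C(C)(C)C | intermediate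
4 | 3,5-bis(tert-butyldimethylsilyloxy)-4-methoxyphenol | COc1c(O[Si](C)(C)C(C)(C)C)cc(O)cc1O[Si](C)(C)C(C)(C)C | intermediate
5 | 2,4-bis(tert-butyldimethylsilyloxy)-6-hydroxy-3-methoxybenzaldehyde | COc1c(O[Si](C)(C)C(C)(C)C)cc(O)c(C=O)c1O[Si](C)(C)C(C)(C)C | intermediate
6 | 2,4-bis(tert-butyldimethylsilyloxy)-3-methoxy-6-(methoxymethoxy)benzaldehyde | COCOc1cc(O[Si](C)(C)C(C)(C)C)c(OC)c(O[Si](C)(C)C(C)(C)C)c1C=O | intermediate
7 | 2,4-dihydroxy-3-methoxy-6-(methoxymethoxy)benzaldehyde | COCOc1cc(O)c(OC)c(O)c1C=O | intermediate
8 | prenyl bromide (1-bromo-3-methylbut-2-ene) | CC(C)=CCBr | starting material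
9 | 2-hydroxy-3-methoxy-6-(methoxymethoxy)-4-(3-methylbut-2-enyloxy)benzaldehyde | COCOc1cc(OCC=C(C)C)c(OC)c(O)c1C=O | intermediate
10 | homovanillic acid (2-(4-hydroxy-3-methoxyphenyl)acetic acid) | COc1cc(CC(=O)O)ccc1O | starting material
11 | methyl 2-(4-hydroxy-3-methoxyphenyl)acetate | COC(=O)Cc1ccc(O)c(OC)c1 | intermediate
12 | methyl 2-[3-methoxy-4-(triisopropylsilyloxy)phenyl]acetate | COC(=O)Cc1ccc(O[Si](C(C)C)(C(C)C)C(C)C)c(OC)c1 | intermediate
13 | 1-methoxy-2-[3-methoxy-4-(triisopropylsilyloxy)phenyl]-1-(trimethylsilyloxy)ethene (mixture of geometric isomers, not isolated) | COC(O[Si](C)(C)C)=Cc1ccc(O[Si](C(C)C)(C(C)C)C(C)C)c(OC)c1 | intermediate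
14 | methyl 2-bromo-2-[3-methoxy-4-(triisopropylsilyloxy)phenyl]acetate (racemic) | COC(=O)C(Br)c1ccc(O[Si](C(C)C)(C(C)C)C(C)C)c(OC)c1 | intermediate
15 | methyl 2-[2-formyl-6-methoxy-3-(methoxymethoxy)-5-(3-methylbut-2-enyloxy)phenoxy]-2-[3-methoxy-4-(triisopropylsilyloxy)phenyl]acetate (racemic) | COC(=O)C(Oc1c(OC)c(OCC=C(C)C)cc(OCOC)c1C=O)c1ccc(O[Si](C(C)C)(C(C)C)C(C)C)c(OC)c1 | intermediate
16 | 2-[2-(hydroxymethyl)-6-methoxy-3-(methoxymethoxy)-5-(3-methylbut-2-enyloxy)phenoxy]-2-[3-methoxy-4-(triisopropylsilyloxy)phenyl]ethanol (racemic) | OCC(Oc1c(OC)c(OCC=C(C)C)cc(OCOC)c1CO)c1ccc(O[Si](C(C)C)(C(C)C)C(C)C)c(OC)c1 | intermediate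
17 | 2-[2-formyl-6-methoxy-3-(methoxymethoxy)-5-(3-methylbut-2-enyloxy)phenoxy]-2-[3-methoxy-4-(triisopropylsilyloxy)phenyl]acetaldehyde (racemic) | O=CC(Oc1c(OC)c(OCC=C(C)C)cc(OCOC)c1C=O)c1ccc(O[Si](C(C)C)(C(C)C)C(C)C)c(OC)c1 | intermediate
18 | 4-hydroxy-8-methoxy-5-(methoxymethoxy)-2-[3-methoxy-4-(triisopropylsilyloxy)phenyl]-7-(3-methylbut-2-enyloxy)chroman-3-one (racemic mixture of diastereomers, not isolated) | COCOc1cc(OCC=C(C)C)c(OC)c2OC(c3ccc(O[Si](C(C)C)(C(C)C)C(C)C)c(OC)c3)C(=O)C(O)c12 | intermediate
19 | 3-hydroxy-8-methoxy-5-(methoxymethoxy)-2-[3-methoxy-4-(triisopropylsilyloxy)phenyl]-7-(3-methylbut-2-enyloxy)chroman-4-one (racemic mixture of diastereomers, not isolated) | COCOc1cc(OCC=C(C)C)c(OC)c2OC(c3ccc(O[Si](C(C)C)(C(C)C)C(C)C)c(OC)c3)C(O)C(=O)c12 | intermediate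
20 | 3-hydroxy-8-methoxy-5-(methoxymethoxy)-2-[3-methoxy-4-(triisopropylsilyloxy)phenyl]-7-(3-methylbut-2-enyloxy)-4H-chromen-4-one | COc1cc(-c2oc3c(OC)c(OCC=C(C)C)cc(OCOC)c3c(=O)c2O)ccc1O[Si](C(C)C)(C(C)C)C(C)C | intermediate
21 | 3-hydroxy-2-(4-hydroxy-3-methoxyphenyl)-8-methoxy-5-(methoxymethoxy)-7-(3-methylbut-2-enyloxy)-4H-chromen-4-one | COc1cc(-c2oc3c(OC)c(OCC=C(C)C)cc(OCOC)c3c(=O)c2O)ccc1O | intermediate
22 | 3,5-dihydroxy-2-(4-hydroxy-3-methoxyphenyl)-8-methoxy-7-(3-methylbut-2-enyloxy)-4H-chromen-4-one | COc1cc(-c2oc3c(OC)c(OCC=C(C)C)cc(O)c3c(=O)c2O)ccc1O | target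

## Step count and least certain steps

Total: 15 steps. Longest linear sequence: 12 steps (steps 1–6 and 10–15); the ring B branch (steps 7–9) joins at step 10.

**Step 13 (key step).**
- What may go wrong: the Breslow intermediate of the α-aryloxy aldehyde may expel the ring A phenoxide before the C–C bond forms. The acceptor aldehyde is hindered and deactivated by two alkoxy groups, so addition is slow, and the result would be an internal redox to an aryl ester. The amine may also trigger aldol closure of the enolisable aldehyde onto the ring A aldehyde.
- Fallback, from 17 back to 20: form the same bond by reductive coupling, which needs neither a carbanion next to the aryloxy group nor a base. SmI2 in THF with t-BuOH at −78 °C should reduce the aromatic aldehyde first, and its ketyl should add to the aliphatic aldehyde to give the flavan-3,4-diol F1. Oxidation of both carbinols with IBX in DMSO gives the 3,4-dione, which enolises to 20.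

**Step 3.**
- What may go wrong: formylation may be slow or incomplete at an ortho carbon that is flanked by a bulky silyloxy group, and silyl ethers may be lost on long heating.
- Fallback, from 4 back to 6: brominate the same carbon with NBS at low temperature to give the bromophenol F2, convert it with MOMCl and i-Pr2NEt into the bromo acetal F3, then carry out bromine–lithium exchange with n-BuLi at −78 °C and quench at once with DMF. This gives 6 directly and bypasses 5.

**Step 10.**
- What may go wrong: the product may enolise at the carbon between aryl, ester and aryloxy and close onto the neighbouring aldehyde (five-membered aldol). The benzylic bromide may solvolyse, and the chelated, doubly flanked phenoxide may react slowly.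
- Fallback, from 12 and 9 back to 15: hydroxylate the enolate of 12 (KN(SiMe3)2, then 2-(phenylsulfonyl)-3-phenyloxaziridine) to the mandelate F4, and join F4 to phenol 9 under Mitsunobu conditions (PPh3, diisopropyl azodicarboxylate, toluene). The ether then forms without base or halide.

**Step 12.**
- What may go wrong: the α-aryl-α-aryloxy aldehyde may enolise, undergo aldol reaction or air oxidation during the double oxidation and isolation. The half-oxidised hydroxy aldehyde may close to a lactol that is oxidised further.
- Fallback, from 16 back to 17: oxidise in two stages. MnO2 in CH2Cl2 should oxidise only the benzylic alcohol to the stable hydroxy aldehyde F5, which can be purified. The remaining primary alcohol is then oxidised with SO3·pyridine, DMSO and i-Pr2NEt at 0 °C, and crude 17 goes straight into step 13.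

**Step 15.**
- What may go wrong: the prenyl ether may ionise in acid (allylic cation) in competition with cleavage of the acetal.
- Fallback, from 20 back to 22: accept the loss and put the prenyl group back. Treat 20 with HCl in MeOH at 50 °C until both the acetal and the allyl ether are cleaved, giving the silylated triol F6. Alkylate F6 with one equivalent of 8 and KHCO3 in DMF; this should go at the 7-hydroxyl, the most acidic one, since the 3- and 5-hydroxyls are chelated to the carbonyl, and gives F7. Bu4NF with AcOH then gives 22.

## Further compounds

F1 | step 13 | 8-methoxy-5-(methoxymethoxy)-2-[3-methoxy-4-(triisopropylsilyloxy)phenyl]-7-(3-methylbut-2-enyloxy)chroman-3,4-diol (racemic mixture of diastereomers) | COCOc1cc(OCC=C(C)C)c(OC)c2OC(c3ccc(O[Si](C(C)C)(C(C)C)C(C)C)c(OC)c3)C(O)C(O)c12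
F2 | step 3 | 2-bromo-3,5-bis(tert-butyldimethylsilyloxy)-4-methoxyphenol | COc1c(O[Si](C)(C)C(C)(C)C)cc(O)c(Br)c1O[Si](C)(C)C(C)(C)C
F3 | step 3 | 1-bromo-2,4-bis(tert-butyldimethylsilyloxy)-3-methoxy-6-(methoxymethoxy)benzene | COCOc1cc(O[Si](C)(C)C(C)(C)C)c(OC)c(O[Si](C)(C)C(C)(C)C)c1Br
F4 | step 10 | methyl 2-hydroxy-2-[3-methoxy-4-(triisopropylsilyloxy)phenyl]acetate (racemic) | COC(=O)C(O)c1ccc(O[Si](C(C)C)(C(C)C)C(C)C)c(OC)c1
F5 | step 12 | 2-{2-hydroxy-1-[3-methoxy-4-(triisopropylsilyloxy)phenyl]ethoxy}-3-methoxy-6-(methoxymethoxy)-4-(3-methylbut-2-enyloxy)benzaldehyde (racemic) | OCC(Oc1c(OC)c(OCC=C(C)C)cc(OCOC)c1C=O)c1ccc(O[Si](C(C)C)(C(C)C)C(C)C)c(OC)c1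
F6 | step 15 | 3,5,7-trihydroxy-8-methoxy-2-[3-methoxy-4-(triisopropylsilyloxy)phenyl]-4H-chromen-4-one | COc1cc(-c2oc3c(OC)c(O)cc(O)c3c(=O)c2O)ccc1O[Si](C(C)C)(C(C)C)C(C)C
F7 | step 15 | 3,5-dihydroxy-8-methoxy-2-[3-methoxy-4-(triisopropylsilyloxy)phenyl]-7-(3-methylbut-2-enyloxy)-4H-chromen-4-one | COc1cc(-c2oc3c(OC)c(OCC=C(C)C)cc(O)c3c(=O)c2O)ccc1O[Si](C(C)C)(C(C)C)C(C)C
A1 | alternative 1 | 1-[4,6-bis(benzyloxy)-3-methoxy-2-(methoxymethoxy)phenyl]-3-(4-benzyloxy-3-methoxyphenyl)-2-(methoxymethoxy)propane-1,3-dione (racemic) | COCOc1c(OC)c(OCc2ccccc2)cc(OCc2ccccc2)c1C(=O)C(OCOC)C(=O)c1ccc(OCc2ccccc2)c(OC)c1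
A2 | alternative 1 | 1,5-bis(benzyloxy)-2-iodo-4-methoxy-3-(methoxymethoxy)benzene | COCOc1c(OC)c(OCc2ccccc2)cc(OCc2ccccc2)c1I
A3 | alternative 1 | 1-(4-benzyloxy-3-methoxyphenyl)-2-(methoxymethoxy)ethanone | COCOCC(=O)c1ccc(OCc2ccccc2)c(OC)c1
A4 | alternative 1 | 3,5,7-trihydroxy-2-(4-hydroxy-3-methoxyphenyl)-8-methoxy-4H-chromen-4-one (limocitrin) | COc1cc(-c2oc3c(OC)c(O)cc(O)c3c(=O)c2O)ccc1O
A5 | alternative 2 | 3,4'-di-O-pivaloyl-7-O-triisopropylsilyl-limocitrin | COc1cc(-c2oc3c(OC)c(O[Si](C(C)C)(C(C)C)C(C)C)cc(O)c3c(=O)c2OC(=O)C(C)(C)C)ccc1OC(=O)C(C)(C)C
A6 | alternative 2 | 2-methoxy-2-{6-[3-methoxy-4-(pivaloyloxy)phenyl]-4-oxo-5-(pivaloyloxy)-4H-pyran-2-yl}acetyl chloride (racemic) | COC(C(=O)Cl)c1cc(=O)c(OC(=O)C(C)(C)C)c(-c2ccc(OC(=O)C(C)(C)C)c(OC)c2)o1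
A7 | alternative 2 | 2-methoxy-2-{6-[3-methoxy-4-(pivaloyloxy)phenyl]-4-oxo-5-(pivaloyloxy)-4H-pyran-2-yl}ethenone (the ketene) | COC(=C=O)c1cc(=O)c(OC(=O)C(C)(C)C)c(-c2ccc(OC(=O)C(C)(C)C)c(OC)c2)o1
A8 | alternative 2 | (triisopropylsilyloxy)acetylene | C#CO[Si](C(C)C)(C(C)C)C(C)C
A9 | alternative 3 | 5,7-di-O-benzyl-3,4'-di-O-pivaloyl-limocitrin | COc1cc(-c2oc3c(OC)c(OCc4ccccc4)cc(OCc4ccccc4)c3c(=O)c2OC(=O)C(C)(C)C)ccc1OC(=O)C(C)(C)C
A10 | alternative 3 | (E)-3-[3,5-bis(benzyloxy)-2-methoxyphenoxy]-3-[3-methoxy-4-(pivaloyloxy)phenyl]-2-(pivaloyloxy)acrylic acid | OC(=O)/C(OC(=O)C(C)(C)C)=C(\Oc1cc(OCc2ccccc2)cc(OCc2ccccc2)c1OC)c1ccc(OC(=O)C(C)(C)C)c(OC)c1
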